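| flask | G | Z | L | temperature | remark | time |
|---|---|---|---|---|---|---|
| summer | 0.20 M | 1 M | 0.80 M | 105 °C | run made earlier |  |
| spring | 0.30 M | 1 M | 0.80 M | 116 °C | run made earlier |  |
| amber | 0.40 M | 1.00 M | 0.800 M | 100 °C |  | 4.0 d |
| red | 0.40 M | 1.00 M | 0.800 M | 120 °C |  | 4.0 d |

summer run (percent of the G charged)

| time / d | X / % | G / % | J / % | D / % |
|---|---|---|---|---|
| 0.333 | 15.0 | 19.8 | 37.4 | 29.1 |
| 0.833 | 14.0 | 10.9 | 55.2 | 22.3 |
| 1.67 | 8.0 | 6.6 | 69.4 | 16.0 |
| 2.50 | 4.2 | 3.4 | 80.2 | 10.4 |

spring run (percent of the G charged)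

| time / h | X / % | G / % | J / % | D / % |
|---|---|---|---|---|
| 4.00 | 10.1 | 16.9 | 39.5 | 33.7 |
| 10.0 | 7.5 | 9.9 | 55.9 | 23.6 |
| 20.0 | 4.2 | 6.8 | 72.9 | 15.3 |
| 25.0 | 3.6 | 5.0 | 77.1 | 13.1 |

(scatter of a reading: 1 percentage point)

- which of these there is most of at the end, counted by the G in it, amber (J / G / X / D)
- which of these there is most of at the end, counted by the G in it, red (J / G / X / D)
- final amount of the leader among these, as a percentage of the G charged, in amber
- final amount of the leader among these, as a percentage of the G charged, in red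

- on the list of suspects stand: G + Z <-> D; G + L -> J; D -> E; D <-> X

I started with the easy step and added up each row of readings. The last row of the summer run comes to 98.2 %, so within the scatter the G charged stands either as J or in a pool of G, D and X, a resting state. But on the list of suspects J comes from G, not from D or X, so I wanted the part of the pool that is G.

Over the last 3 rows of the summer run, G makes up 0.218 of G, D and X together, and I call this fraction of the pool the free share. The pool fell from 47.2 % to 18.0 % across those rows, yet the share read 0.231 and then 0.189, and 1 percentage point on a G of 3.4 % is scatter enough for that. So I froze it. The same rows of the spring run read 0.244.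

The forecast put J ahead in amber and J ahead in red, at 70 % and 94 %, on the ground that “G, D and X equilibrate quickly, within hours”. My own step from there was this: J at 70 % in amber leaves, with E neglected, a pool of 30.0 %, so the frozen share gives G of 6.54 %.

Amber gave J at 77.5 % and red gave J at 97.0 %, and in amber the step from G and L to J had done half of its turnover up to the asked time by 0.531 d.

    G + Z ⇌ D (K = 1.70 M⁻¹, k = 0.140 M⁻¹ h⁻¹, Ea = 102 kJ mol⁻¹, ΔH = 14.0 kJ mol⁻¹)
    G + L → J (k = 0.100 M⁻¹ h⁻¹, Ea = 96.0 kJ mol⁻¹)
    D → E (k = 4.80 × 10⁻⁴ h⁻¹, Ea = 128 kJ mol⁻¹)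
    D ⇌ X (K = 0.740, k = 0.0880 h⁻¹, Ea = 109 kJ mol⁻¹, ΔH = −62.0 kJ mol⁻¹)
    (constants at 100 °C)

The amber pool ended at 21.7 %, with G at 4.61 %. Its share was 0.213, close to the frozen 0.218. A neighbour flask, like amber but with Z cut to 0.40 M, ended with a share of 0.356, higher than amber's, and with J at 89.6 %.

The runs stem from a simulated flask from invented constants.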